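**Retrosynthetic overview**
1. (−)-Pipoxide 13 comes from endoperoxide 12 by P(OMe)3-induced syn-SN2' ring contraction. 12 comes from a [4+2] cycloaddition of singlet oxygen to dienol 11 on the face of its free C2–OH, and this step fixes C1 and C6.
2. 11 comes from dienetriol 10 by regioselective dibenzoylation. 10 comes from dihydroxy-dienoate 9 (DIBAL-H), and 9 from cyclohexenes 8/7 by vinylogous E1cB elimination.
3. 7 comes from diene 6 by RCM. 6 comes from a chelation-controlled indium Barbier coupling of bromocrotonate 4 with enal 5, which arises by Vasella fragmentation of iodofuranoside 3 made from D-arabinose 1 (sugar C2 becomes pipoxide C3).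
4. Ring order: carbocycle (RCM, step 4), then 2,3-dioxabicyclo[2.2.2]octene (cycloaddition, step 9), then oxirane (same flask).

Assumption: the target is taken exactly as drawn, i.e. (1R,2R,3S,6S), with the oxirane cis to C2–OH and trans to C3–OBz.
Locants C1–C7 in the comments are those of pipoxide: C1 is quaternary and bears C7H2OBz, C2 carries OH, C3 carries OBz, C4=C5 is the alkene, and C6 is the epoxide CH. The systematic names carry their own locants.

**Step 1**
Reactants: 1 D-arabinose
Product: 2 methyl D-arabinofuranoside (α/β mixture)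
Conditions: MeOH, H2SO4 (cat.), rt, 5 h; then basic resin
Reagents that add atoms: methanol, CO
Why: Kinetic Fischer glycosidation traps the pentose as the furanoside, leaving O5 as the only primary hydroxyl; C2–C4 are untouched, and the anomeric mixture is irrelevant because C1 is unmasked again in step 3.

**Step 2**
Reactants: 2 methyl D-arabinofuranoside
Product: 3 methyl 5-deoxy-5-iodo-D-arabinofuranoside
Conditions: I2, PPh3, imidazole, THF, reflux
Reagents that add atoms: iodine, II
Why: In this Garegg–Samuelsson (Appel-type) iodination the oxyphosphonium salt is displaced by iodide (SN2) only at the unhindered primary carbinol, so no protecting groups are needed.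

**Step 3**
Reactants: 3 methyl 5-deoxy-5-iodo-D-arabinofuranoside; 4 tert-butyl (E)-4-bromobut-2-enoate
Product: 6 tert-butyl (3S,4S,5R)-3,4,5-trihydroxy-2-vinylhept-6-enoate (C2 epimers), via (2S,3R)-2,3-dihydroxypent-4-enal 5 (not isolated)
Conditions: Zn dust, THF/H2O 4:1, sonication, 40 °C; filter; then In powder, 4, rt
Reagents that add atoms: none
Why: Bernet–Vasella reductive fragmentation gives enal 5 with both sugar centres intact, and the allylindium from 4 then adds through its γ-carbon (Barbier, SE2') to the Cram chelate of the free α-hydroxy aldehyde, which sets the new carbinol (future C2) syn/threo to the bought centre (future C3); the ester-bearing centre is a mixture that step 6 erases, and the tert-butyl ester suppresses lactonisation.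

**Step 4**
Reactants: 6 tert-butyl (3S,4S,5R)-3,4,5-trihydroxy-2-vinylhept-6-enoate
Product: 7 tert-butyl (4R,5S,6S)-4,5,6-trihydroxycyclohex-2-ene-1-carboxylate (all-trans triol, C1 epimers)
Conditions: Hoveyda–Grubbs II (3 mol %), CH2Cl2, 40 °C
Reagents that add atoms: none
Why: Ring-closing metathesis of two monosubstituted olefins to an unstrained cyclohexene is fast, tolerates free hydroxyls, touches no stereocentre and is driven by loss of ethene.

**Step 5**
Reactants: 7 tert-butyl (4R,5S,6S)-4,5,6-trihydroxycyclohex-2-ene-1-carboxylate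
Product: 8 tert-butyl (4R,5R,6S)-5,6-dihydroxy-4-(pivaloyloxy)cyclohex-2-ene-1-carboxylate
Conditions: PivCl (1.1 equiv), pyridine, CH2Cl2, 0 °C
Reagents that add atoms: pivaloyl chloride, CC(C)(C)C(=O)Cl
Why: In this sterically governed regioselective acylation the allylic C4–OH, flanked by an sp2 CH, reacts first with the bulky acyl chloride (as O3 does in glucal), whereas C2–OH is shielded by and hydrogen-bonded to the tert-butyl ester and C3–OH is flanked on both sides.

**Step 6**
Reactants: 8 tert-butyl (4R,5R,6S)-5,6-dihydroxy-4-(pivaloyloxy)cyclohex-2-ene-1-carboxylate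
Product: 9 tert-butyl (5S,6S)-5,6-dihydroxycyclohexa-1,3-diene-1-carboxylate
Conditions: DBU (2 equiv), THF, 0 °C → rt
Reagents that add atoms: none
Why: In this vinylogous E1cB (1,4-) elimination DBU removes the doubly activated H1 (α to the ester and allylic) and the dienolate expels the δ-pivalate, so both C1 epimers converge on one dienoate; C2 and C3 stay intact because hydroxide at C2 is not a leaving group.

**Step 7**
Reactants: 9 tert-butyl (5S,6S)-5,6-dihydroxycyclohexa-1,3-diene-1-carboxylate
Product: 10 (1S,2S)-3-(hydroxymethyl)cyclohexa-3,5-diene-1,2-diol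
Conditions: DIBAL-H (6 equiv), CH2Cl2/THF, −78 → 0 °C; Rochelle salt
Reagents that add atoms: none
Why: DIBAL-H reduces the conjugated ester in 1,2-fashion to the allylic alcohol without touching the diene or the two carbinol centres, and the non-acidic work-up avoids aromatisation.

**Step 8**
Reactants: 10 (1S,2S)-3-(hydroxymethyl)cyclohexa-3,5-diene-1,2-diol
Product: 11 [(5S,6S)-5-(benzoyloxy)-6-hydroxycyclohexa-1,3-dien-1-yl]methyl benzoate
Conditions: BzCl (2.1 equiv), pyridine, CH2Cl2, −40 → −10 °C
Reagents that add atoms: benzoyl chloride, O=C(Cl)c1ccccc1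
Why: This regioselective benzoylation follows the reactivity order of the 3,6-di-O-acylation of glucal: the primary C7–OH and the allylic C3–OH next to an unsubstituted sp2 CH react, while C2–OH, wedged between C3 and the substituted C1, stays free.

**Step 9**
Reactants: 11 [(5S,6S)-5-(benzoyloxy)-6-hydroxycyclohexa-1,3-dien-1-yl]methyl benzoate
Product: 13 (−)-pipoxide, [(1R,2R,3S,6S)-3-(benzoyloxy)-2-hydroxy-7-oxabicyclo[4.1.0]hept-4-en-1-yl]methyl benzoate, via [(1R,4R,7R,8R)-8-(benzoyloxy)-7-hydroxy-2,3-dioxabicyclo[2.2.2]oct-5-en-1-yl]methyl benzoate 12 (not isolated)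
Conditions: O2, TPP (1 mol %), hν, CH2Cl2, −20 °C; then P(OMe)3 (1.2 equiv), −20 °C → rt
Reagents that add atoms: dioxygen, O=O
Why: Singlet oxygen adds to the s-cis diene in a suprafacial [4+2] cycloaddition (hetero-Diels–Alder) on the face syn to the hydrogen-bond-donating C2–OH and anti to the pseudo-axial C3 benzoate, which fixes C1–O; trimethyl phosphite then attacks the less hindered oxygen on C4 and the C1 alkoxide closes on C6 in a syn-SN2', setting C6 and giving the cis-epoxy alcohol with the alkene at C4=C5.

**Compound list**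
1 | D-arabinose | O=C[C@@H](O)[C@H](O)[C@H](O)CO | starting material
2 | methyl D-arabinofuranoside (α/β) | COC1O[C@H](CO)[C@@H](O)[C@@H]1O | intermediate
3 | methyl 5-deoxy-5-iodo-D-arabinofuranoside (α/β) | COC1O[C@H](CI)[C@@H](O)[C@@H]1O | intermediate
4 | tert-butyl (E)-4-bromobut-2-enoate | CC(C)(C)OC(=O)/C=C/CBr | starting material
5 | (2S,3R)-2,3-dihydroxypent-4-enal | O=C[C@@H](O)[C@H](O)C=C | intermediate
6 | tert-butyl (3S,4S,5R)-3,4,5-trihydroxy-2-vinylhept-6-enoate (C2 epimers) | C=CC(C(=O)OC(C)(C)C)[C@H](O)[C@@H](O)[C@H](O)C=C | intermediate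
7 | tert-butyl (4R,5S,6S)-4,5,6-trihydroxycyclohex-2-ene-1-carboxylate (C1 epimers) | O[C@@H]1[C@@H](O)[C@H](O)C=CC1C(=O)OC(C)(C)C | intermediate
8 | tert-butyl (4R,5R,6S)-5,6-dihydroxy-4-(pivaloyloxy)cyclohex-2-ene-1-carboxylate (C1 epimers) | O[C@@H]1[C@@H](O)[C@H](OC(=O)C(C)(C)C)C=CC1C(=O)OC(C)(C)C | intermediate
9 | tert-butyl (5S,6S)-5,6-dihydroxycyclohexa-1,3-diene-1-carboxylate | O[C@@H]1[C@@H](O)C=CC=C1C(=O)OC(C)(C)C | intermediate
10 | (1S,2S)-3-(hydroxymethyl)cyclohexa-3,5-diene-1,2-diol | O[C@@H]1[C@@H](O)C=CC=C1CO | intermediate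
11 | [(5S,6S)-5-(benzoyloxy)-6-hydroxycyclohexa-1,3-dien-1-yl]methyl benzoate | O[C@@H]1[C@@H](OC(=O)c2ccccc2)C=CC=C1COC(=O)c1ccccc1 | intermediate
12 | [(1R,4R,7R,8R)-8-(benzoyloxy)-7-hydroxy-2,3-dioxabicyclo[2.2.2]oct-5-en-1-yl]methyl benzoate | O=C(OC[C@]12OO[C@H](C=C1)[C@H](OC(=O)c1ccccc1)[C@H]2O)c1ccccc1 | intermediate
13 | (−)-pipoxide | O=C(OC[C@]12O[C@H]1C=C[C@H](OC(=O)c1ccccc1)[C@H]2O)c1ccccc1 | target

**Total step count:** 9. **Longest linear sequence:** 9 (from D-arabinose; 4 is purchased).

**Steps most likely to fail**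

Step 5 (acylation at the wrong hydroxyl; a C2 ester would β-eliminate and aromatise in step 6). The fallback sets out from 7 and returns at 9. It draws its selectivity from mechanism instead of sterics. NCS/Me2S in CH2Cl2 at −20 °C turns all three hydroxyls into alkoxysulfonium salts, but only the allylic one is displaced by chloride. This gives tert-butyl (5R,6S)-4-chloro-5,6-dihydroxycyclohex-2-ene-1-carboxylate F1, and aqueous work-up returns the two saturated carbinols unchanged. DBU then removes H1 and chloride in the same vinylogous E1cB sense to give 9.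

Step 8 (competing C2 benzoylation, tribenzoate formation or acyl migration). The fallback sets out from 10 and returns at 11. (t-Bu)2Si(OTf)2 with 2,6-lutidine ties the 1,3-related C7–OH and C2–OH into a six-membered silylene, (8S,8aS)-2,2-di-tert-butyl-8,8a-dihydro-4H-benzo[d][1,3,2]dioxasilin-8-ol F2, in which C3–OH is the only free hydroxyl. Exhaustive benzoylation gives its 8-benzoate, (8S,8aS)-2,2-di-tert-butyl-8,8a-dihydro-4H-benzo[d][1,3,2]dioxasilin-8-yl benzoate F3. Pyridine-buffered HF·pyridine releases (1S,6S)-6-hydroxy-5-(hydroxymethyl)cyclohexa-2,4-dien-1-yl benzoate F4. One equivalent of BzCl with collidine at −40 °C then acylates the primary alcohol only, giving 11.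

Step 9 (insufficient facial selectivity, phosphite attack at the C1 oxygen giving the 4,5-epoxide, or ene products). The fallback sets out from 11 and returns at 13 in one operation. VO(acac)2 (cat.) with t-BuOOH in CH2Cl2 at 0 °C performs a hydroxyl-directed epoxidation. The vanadate ester of C2–OH delivers oxygen syn to the trisubstituted allylic C1=C6 bond only and leaves C4=C5 untouched. This fallback makes no new compound (F0).

**Further compounds**
F1 | step 5 | tert-butyl (5R,6S)-4-chloro-5,6-dihydroxycyclohex-2-ene-1-carboxylate | O[C@@H]1[C@@H](O)C(Cl)C=CC1C(=O)OC(C)(C)C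
F2 | step 8 | (8S,8aS)-2,2-di-tert-butyl-8,8a-dihydro-4H-benzo[d][1,3,2]dioxasilin-8-ol | O[C@H]1C=CC=C2CO[Si](C(C)(C)C)(C(C)(C)C)O[C@H]12
F3 | step 8 | (8S,8aS)-2,2-di-tert-butyl-8,8a-dihydro-4H-benzo[d][1,3,2]dioxasilin-8-yl benzoate | O=C(O[C@H]1C=CC=C2CO[Si](C(C)(C)C)(C(C)(C)C)O[C@H]12)c1ccccc1
F4 | step 8 | (1S,6S)-6-hydroxy-5-(hydroxymethyl)cyclohexa-2,4-dien-1-yl benzoate | O[C@@H]1[C@@H](OC(=O)c2ccccc2)C=CC=C1CO
F0 | step 9 | none | none
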